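(The earlier runs and the new flask are simulated on assumed constants; noise was put on by code.)

I compare two times.

| flask | left-handed substrate | right-handed substrate | coupling partner | free catalyst | racemization catalyst | remark | time |
|---|---|---|---|---|---|---|---|
| dawn | 0.25 M | 0.25 M | 1 M | 2 mM | 5 mM | run made earlier |  |
| midnight | 0.25 M | 0.25 M | 1 M | 3.1 mM | 5 mM | run made earlier |  |
| summer | 0.25 M | 0.25 M | 2 M | 1.4 mM | 5 mM | run made earlier |  |
| flask | 0.25 M | 0.25 M | 1.00 M | 1.4 mM | 5.0 mM |  | 25 h |

| run | time / h | left-handed product / % | right-handed product / % | left-handed substrate / % |
|---|---|---|---|---|
| dawn | 4.00 | 37.0 | 24.0 | 12.8 |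
| dawn | 10.0 | 49.4 | 35.8 | 3.6 |
| dawn | 20.0 | 53.4 | 42.7 | 0.8 |
| dawn | 30.0 | 55.5 | 44.0 | 0.3 |
| midnight | 8.00 | 51.1 | 38.5 | 2.7 |
| midnight | 15.0 | 53.3 | 43.8 | 0.4 |
| midnight | 25.0 | 53.9 | 46.0 | 0 |
| midnight | 30.0 | 54.1 | 45.8 | 0.2 |
| summer | 2.50 | 38.2 | 23.4 | 13.1 |
| summer | 6.00 | 48.4 | 36.3 | 3.1 |
| summer | 12.0 | 52.4 | 43.4 | 0.4 |
| summer | 30.0 | 52.2 | 46.3 | 0 |

(readings scatter by 0.5 percentage points)

1. left-handed product and right-handed product together, in percent of the left-handed substrate and right-handed substrate charged together, at 25 h
2. excess of left-handed product over right-handed product in the product at 25 h
3. whether the exchange between left-handed substrate and right-handed substrate keeps pace with the reaction: how far the product's excess at 25 h gets from its value without exchange to its value with instant exchange (above 80% keeps pace, below 20% hardly takes part, else lags behind)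

- free catalyst is single-handed; left-handed substrate and right-handed substrate are mirror images of each other, charged as a racemate, each of them at the stated concentration
- an excess is the difference of the two amounts in percent of their sum
- an excess is below zero if the other one leads

This is a dynamic kinetic resolution. The runs start racemic, so when both substrates have reacted, each net crossing from right-handed to left-handed substrate has widened the product gap by two. The net crossing follows c(right-handed substrate) − c(left-handed substrate), which the dawn balance gives at each reading. Its area, by straight lines between readings, is 1.50 h. The last dawn gap reads 12 percentage points, with 0.500% unreacted, so area over gap gives a mean exchange time of 13.1 h.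

The second time is the mean substrate lifetime, the area under the unreacted fraction. Dawn reads 5.55 h. Dawn and the flask match in coupling partner and racemization catalyst, so I keep the exchange time and scale the lifetime inversely with free catalyst, which gives 7.93 h for the flask, shorter than the exchange time.

My exchange share, lifetime over lifetime plus exchange time, is 37.8% for the flask. That lies between 20% and 80%, so I expect lagging.

The forecast gives yield 94.8%, excess 14.7% and lags behind: “roughly a quarter of the way, so exchange lags behind, though near the threshold”. My share stands higher.

The flask gives yield 93.4%, excess 15.4% and lags behind, having gone 29% of the way, below my share.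

    coupling partner + free catalyst + left-handed substrate → free catalyst + left-handed product (k = 0.0620 /M²/s)
    coupling partner + free catalyst + right-handed substrate → free catalyst + right-handed product (k = 0.0290 /M²/s)
    left-handed substrate + racemization catalyst ⇌ right-handed substrate + racemization catalyst, rate k3*[racemization catalyst]*[left-handed substrate] forward; the back reaction follows from the equilibrium constant (k = 0.00270 /M/s)
    2 coupling partner → self-condensation product (k = 2.60 × 10⁻⁶ /M/s)
    coupling partner + racemization catalyst → spent catalyst (k = 1.80 × 10⁻⁵ /M/s)

At 25.0 h the flask holds 41.8% of its racemization catalyst, and its relaxation half-life at that moment, both ways together, of 17.1 h means a time of 24.7 h, longer than my dawn mean. For a neighbour flask with 0.0056 M of free catalyst, my scaling gives a lifetime of 1.98 h and a share of 13.2%. Scaling the dawn gap by share then gives 5.08% for that neighbour, which itself gives at >99.9% yield an excess of 5.51%.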